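The route cuts the pyranone ring (O1'–C2'–C3'–C4'–C4a'–C8a') of the 5,7-dimethoxychromone at three bonds: C4a'–C4', C4'–C3' and O1'–C2'. C2' and C3' then become the terminal alkyne C8≡C9 of an enantiopure 3-hydroxynon-8-ynoate. C4' becomes carbon monoxide, and O1'/C4a' become the neighbouring C–O and C–I carbons of an iodinated phloroglucinol dimethyl ether. One palladium-catalysed carbonylative annulation in diethylamine joins the three pieces, closes the ring and delivers the target directly. The aryl partner is carried as its O-acetate, which is less electron-rich and is unmasked by the amine in the flask. The alkyne partner carries the finished C3 (S) carbinol and the methyl ester.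

Key step: step 5

Assumption: the enzyme of step 4 is the S-selective hit of a commercial ketoreductase panel; C3 is S because O > C2 > C4 > H, and the configuration of the hydroxy ester would be checked by Mosher ester analysis before the fragments are joined.

Step 1
Reactants: 1 3,5-dimethoxyphenol
Product: 2 2-iodo-3,5-dimethoxyphenol
Conditions: NIS (1.0 equiv), CH2Cl2, −20 → 0 °C, dark
Reagents that add atoms: N-iodosuccinimide, O=C1CCC(=O)N1I
Why: Electrophilic aromatic iodination (SEAr) of a phloroglucinol-type ring needs no acid, and the two equivalent positions ortho to the free hydroxyl (C2/C6, also para to a methoxy group and reachable by hydrogen-bond-guided NIS) should react ahead of C4, which is wedged between two methoxy groups, while one equivalent of reagent at low temperature holds back a second iodination and chromatography removes any 4-iodo isomer.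

Step 2
Reactants: 2 2-iodo-3,5-dimethoxyphenol
Product: 3 2-iodo-3,5-dimethoxyphenyl acetate
Conditions: Ac2O (1.5 equiv), pyridine, 0 °C → rt
Reagents that add atoms: acetic anhydride, CC(=O)OC(C)=O
Why: Pyridine-mediated O-acetylation of a phenol is reliable even next to iodine, and the ester removes phenoxide donation into the C–I carbon, makes the light- and acid-sensitive iodophenol storable, and needs no separate removal because the amine of step 5 cleaves it.

Step 3
Reactants: 4 hept-6-ynoic acid; 5 potassium monomethyl malonate
Product: 9 methyl 3-oxonon-8-ynoate, via 1-(hept-6-ynoyl)imidazole 6 (not isolated), via magnesium methyl malonate 7 (not isolated), via acylmalonic half-ester 8 (not isolated)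
Conditions: (i) 4, CDI (1.1 equiv), THF, rt; (ii) 5 (2 equiv), MgCl2, Et3N, MeCN, rt, then the solution from (i), rt → 40 °C; 1 M HCl work-up
Reagents that add atoms: potassium monomethyl malonate (= reactant 5), COC(=O)CC(=O)[O-].[K+]
Why: Masamune–Brooks homologation, in which the acyl imidazolide 6 C-acylates the chelated magnesium enolate of 7 and the resulting half-ester 8 loses CO2 to give the β-keto ester under near-neutral conditions that leave the terminal alkyne untouched.

Step 4
Reactants: 9 methyl 3-oxonon-8-ynoate
Product: 10 methyl (S)-3-hydroxynon-8-ynoate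
Conditions: S-selective ketoreductase, NADP+ (cat), iPrOH (10 vol %), potassium phosphate buffer pH 7, 30 °C
Reagents that add atoms: none
Why: Ketoreductase-catalysed asymmetric reduction of an aliphatic β-keto ester, a standard substrate class for these enzymes, transfers the NADPH hydride inside the chiral active site to the Re face of C3 and so sets the S carbinol, with isopropanol recycling the cofactor, and unlike a ruthenium/H2 hydrogenation it cannot touch the terminal alkyne.

Step 5
Reactants: 3 2-iodo-3,5-dimethoxyphenyl acetate (1.2 equiv); 10 methyl (S)-3-hydroxynon-8-ynoate; 11 carbon monoxide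
Product: 14 penithochromone Q [methyl (S)-7-(5,7-dimethoxy-4-oxo-4H-chromen-2-yl)-3-hydroxyheptanoate], via acetoxyaryl ynone 12 (not isolated), via hydroxyaryl enaminone 13 (not isolated)
Conditions: PdCl2(PPh3)2 (5 mol %), dppp (5 mol %), thiourea (5 mol %), CO (1 atm), DBU (2 equiv), Et2NH, 40 °C
Reagents that add atoms: carbon monoxide (= reactant 11), [C-]#[O+]
Why: Pd(0) inserts into the C–I bond of 3, CO insertion gives the 2-acetoxy-4,6-dimethoxybenzoyl–palladium species, and base-assisted transfer of the alkynyl group of 10 followed by reductive elimination forms C4a'–C4' and C4'–C3' in ynone 12. Diethylamine then adds to C2' of 12 and strips the acetyl group to give enaminone 13, whose phenoxide attacks C2' and expels the amine, forming O1'–C2'. This is the known palladium-catalysed carbonylative Sonogashira-type annulation of o-iodophenols and their acetates with terminal alkynes to 2-substituted chromones, run here without copper so that direct alkynylation and alkyne dimerisation stay slow. The pyranone closes by a 6-endo-trig addition–elimination (formally 6-endo-dig on the ynone), and the 5-exo closure to the aurone is shut off because C2' is the only electrophilic carbon left in 13. No stereocentre is created, and C3, separated from the alkyne by four methylenes, could only be scrambled by retro-aldol or elimination–readdition, neither of which is expected for a free β-hydroxy ester at 40 °C. The step needs the acylpalladium to be captured by the alkyne and not by diethylamine or the free C3 hydroxyl: the two ortho substituents shield the acyl carbon against direct attack of the bulky amine and of the hindered, neutral secondary alcohol (which the amine outnumbers in any case), the unhindered acidic C9–H lets the acetylide arrive through the metal, and the acetate keeps the ring from turning into an electron-rich phenoxide before oxidative addition.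

Compound list
1 | 3,5-dimethoxyphenol | COc1cc(O)cc(OC)c1 | starting material
2 | 2-iodo-3,5-dimethoxyphenol | Oc1cc(OC)cc(OC)c1I | intermediate
3 | 2-iodo-3,5-dimethoxyphenyl acetate | CC(=O)Oc1cc(OC)cc(OC)c1I | intermediate
4 | hept-6-ynoic acid | C#CCCCCC(=O)O | starting material
5 | potassium monomethyl malonate | COC(=O)CC(=O)[O-].[K+] | starting material
6 | 1-(hept-6-ynoyl)imidazole | C#CCCCCC(=O)n1ccnc1 | intermediate (not isolated)
7 | magnesium bis(monomethyl malonate) | COC(=O)CC(=O)[O-].COC(=O)CC(=O)[O-].[Mg+2] | intermediate (not isolated)
8 | 2-(methoxycarbonyl)-3-oxonon-8-ynoic acid (C2 labile, racemic) | C#CCCCCC(=O)C(C(=O)O)C(=O)OC | intermediate (not isolated)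
9 | methyl 3-oxonon-8-ynoate | COC(=O)CC(=O)CCCCC#C | intermediate
10 | methyl (S)-3-hydroxynon-8-ynoate | COC(=O)C[C@@H](O)CCCCC#C | intermediate
11 | carbon monoxide | [C-]#[O+] | starting material
12 | methyl (S)-10-(2-acetoxy-4,6-dimethoxyphenyl)-3-hydroxy-10-oxodec-8-ynoate | COC(=O)C[C@@H](O)CCCCC#CC(=O)c1c(OC(C)=O)cc(OC)cc1OC | intermediate (not isolated)
13 | methyl (S,E)-8-(diethylamino)-3-hydroxy-10-(2-hydroxy-4,6-dimethoxyphenyl)-10-oxodec-8-enoate | COC(=O)C[C@@H](O)CCCC/C(N(CC)CC)=C\C(=O)c1c(O)cc(OC)cc1OC | intermediate (not isolated)
14 | penithochromone Q, methyl (S)-7-(5,7-dimethoxy-4-oxo-4H-chromen-2-yl)-3-hydroxyheptanoate | COC(=O)C[C@@H](O)CCCCc1cc(=O)c2c(OC)cc(OC)cc2o1 | target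

Total step count: 5, in two convergent branches. Longest linear sequence: 3 steps (1 → 2 → 3 → 14, or 4 → 9 → 10 → 14).

Steps most likely to fail

1. Step 5.
- **What may go wrong:** Oxidative addition at the doubly ortho-oxygenated, electron-rich C–I bond may be slower under CO than catalyst decay. Capture of the acylpalladium by diethylamine, reductive loss of iodine or early loss of the acetyl group could then outrun alkynyl transfer.
- **Fallback:** It sets out from 10 and returns at 14. C4' is brought in at the carboxylic acid oxidation level instead of as CO, so no insertion into the aryl iodide is needed.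
  - 10 is silylated (TBSCl, imidazole, DMF) to methyl (S)-3-[(tert-butyldimethylsilyl)oxy]non-8-ynoate F1, because a free alcohol would be acylated.
  - Commercial 2-hydroxy-4,6-dimethoxybenzoic acid is acetylated (Ac2O, pyridine) to 2-acetoxy-4,6-dimethoxybenzoic acid F2. Oxalyl chloride and catalytic DMF convert this into 2-acetoxy-4,6-dimethoxybenzoyl chloride F3.
  - Acyl Sonogashira coupling of F1 with F3 (PdCl2(PPh3)2, CuI, Et3N, THF, rt) should give methyl (S)-10-(2-acetoxy-4,6-dimethoxyphenyl)-3-[(tert-butyldimethylsilyl)oxy]-10-oxodec-8-ynoate F4.
  - Diethylamine in MeCN at rt to 40 °C removes the acetate and closes the pyranone through the enaminone, giving methyl (S)-3-[(tert-butyldimethylsilyl)oxy]-7-(5,7-dimethoxy-4-oxo-4H-chromen-2-yl)heptanoate F5.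
  - HF·pyridine in THF, chosen over basic fluoride to avoid β-elimination, releases 14.

2. Step 4.
- **What may go wrong:** The two ketone substituents are similar in size, so no panel enzyme may combine full conversion with high facial selectivity. Esterase activity in the enzyme preparation could also erode the methyl ester.
- **Fallback:** It sets out from 4 and returns at 10. The carbinol is made by forming the C2–C3 bond under auxiliary control instead of by reduction.
  - 4 is converted (CDI, MeNHOMe·HCl, CH2Cl2) into N-methoxy-N-methylhept-6-ynamide F6, which is reduced with DIBAL-H at −78 °C to hept-6-ynal F7.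
  - The chlorotitanium enolate of commercial (S)-3-acetyl-4-isopropyl-1,3-thiazolidine-2-thione (TiCl4, iPr2NEt, CH2Cl2, −78 °C) adds to F7 in a Nagao-type acetate aldol. Through the sulfur-chelated chair transition state this is expected to give (S)-3-hydroxy-1-[(S)-4-isopropyl-2-thioxo-1,3-thiazolidin-3-yl]non-8-yn-1-one F8.
  - The minor diastereomer is removed by chromatography, so enantiopurity does not depend on the level of induction.
  - Methanol with imidazole displaces the auxiliary and gives 10 directly.

3. Step 1.
- **What may go wrong:** The iodinating agent may attack C4, a second iodination may occur, and acid may promote migration or loss of iodine during isolation. Each would erode the supply of the correct regioisomer.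
- **Fallback:** It sets out from 1 and returns at 2. The position is fixed by directed ortho-metalation instead of by electrophilic substitution.
  - 1 is carbamoylated (ClC(O)NEt2, K2CO3, MeCN, reflux) to 3,5-dimethoxyphenyl N,N-diethylcarbamate F9.
  - s-BuLi/TMEDA in THF at −78 °C lithiates the position flanked by the carbamate, the strongest directing group present, and a cooperating methoxy group. An iodine quench gives 2-iodo-3,5-dimethoxyphenyl N,N-diethylcarbamate F10.
  - Basic hydrolysis (NaOH, EtOH, reflux), which avoids acid on the iodoarene, returns 2.

Further compounds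
F1 | step 5 | methyl (S)-3-[(tert-butyldimethylsilyl)oxy]non-8-ynoate | COC(=O)C[C@@H](O[Si](C)(C)C(C)(C)C)CCCCC#C
F2 | step 5 | 2-acetoxy-4,6-dimethoxybenzoic acid | CC(=O)Oc1cc(OC)cc(OC)c1C(=O)O
F3 | step 5 | 2-acetoxy-4,6-dimethoxybenzoyl chloride | CC(=O)Oc1cc(OC)cc(OC)c1C(=O)Cl
F4 | step 5 | methyl (S)-10-(2-acetoxy-4,6-dimethoxyphenyl)-3-[(tert-butyldimethylsilyl)oxy]-10-oxodec-8-ynoate | COC(=O)C[C@@H](O[Si](C)(C)C(C)(C)C)CCCCC#CC(=O)c1c(OC(C)=O)cc(OC)cc1OC
F5 | step 5 | methyl (S)-3-[(tert-butyldimethylsilyl)oxy]-7-(5,7-dimethoxy-4-oxo-4H-chromen-2-yl)heptanoate | COC(=O)C[C@@H](O[Si](C)(C)C(C)(C)C)CCCCc1cc(=O)c2c(OC)cc(OC)cc2o1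
F6 | step 4 | N-methoxy-N-methylhept-6-ynamide | C#CCCCCC(=O)N(C)OC
F7 | step 4 | hept-6-ynal | C#CCCCCC=O
F8 | step 4 | (S)-3-hydroxy-1-[(S)-4-isopropyl-2-thioxo-1,3-thiazolidin-3-yl]non-8-yn-1-one | C#CCCCC[C@H](O)CC(=O)N1[C@@H](C(C)C)CSC1=S
F9 | step 1 | 3,5-dimethoxyphenyl N,N-diethylcarbamate | CCN(CC)C(=O)Oc1cc(OC)cc(OC)c1
F10 | step 1 | 2-iodo-3,5-dimethoxyphenyl N,N-diethylcarbamate | CCN(CC)C(=O)Oc1cc(OC)cc(OC)c1I
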